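The butyrolactone ring (O1, C2, C3, C4, C5) carries the same 3,4,5-trimethoxybenzyl group on C3 and on C4, both with R configuration. The target is therefore one oxidation away from a C2-symmetric 1,4-diol, and its C3–C4 bond links two identical arylpropanoyl units α-carbon to α-carbon. That bond is made by oxidative dimerisation of a single chiral enolate, which in one operation should give the whole lignan carbon skeleton and both stereocentres. The precursor is the N-acyl oxazolidinone of 3-(3,4,5-trimethoxyphenyl)propanoic acid bearing the (S)-4-benzyl auxiliary. Reductive removal of both auxiliaries and oxidative lactonisation of the diol, whose two CH2OH groups are homotopic, complete the synthesis.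

Key step: step 4

Remark: the target SMILES is read as the trans-(3R,4R) lactone (ring numbering O1, C2 carbonyl, C3, C4, C5). Acids 4 and 5 can also be bought, so the route may be entered at either to save up to two steps.

Step 1
Reactants: 1 3,4,5-trimethoxybenzaldehyde; 2 malonic acid
Product: 4 (E)-3,4,5-trimethoxycinnamic acid, via arylidenemalonic acid 3 (not isolated)
Conditions: pyridine, piperidine (cat.), 100 °C; aq. HCl
Reagents that add atoms: none
Why: Knoevenagel–Doebner condensation, in which amine-catalysed condensation of 1 with malonic acid gives 3, which loses CO2 in hot pyridine to give the conjugated acid in its thermodynamically preferred E geometry (removed again in step 2).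

Step 2
Reactants: 4 (E)-3,4,5-trimethoxycinnamic acid
Product: 5 3-(3,4,5-trimethoxyphenyl)propanoic acid
Conditions: H2 (1 atm), 10% Pd/C, EtOAc–MeOH, rt
Reagents that add atoms: none
Why: Heterogeneous catalytic hydrogenation of the conjugated C=C bond, which should leave the aryl methyl ethers, the arene and the carboxylic acid untouched because no benzylic C–O or C–halogen bond is present.

Step 3
Reactants: 5 3-(3,4,5-trimethoxyphenyl)propanoic acid; 6 (S)-4-benzyl-2-oxazolidinone
Product: 8 (S)-4-benzyl-3-[3-(3,4,5-trimethoxyphenyl)propanoyl]oxazolidin-2-one, via mixed pivalic anhydride 7 (not isolated)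
Conditions: PivCl, Et3N, THF, −20 °C; then LiCl, 6, −20 °C to rt
Reagents that add atoms: pivaloyl chloride, CC(C)(C)C(=O)Cl (its acyl group is carried only by intermediate 7 and leaves again as pivalic acid)
Why: N-acylation of an oxazolidinone by the mixed-anhydride method, in which the LiCl-activated N–H of 6 (deprotonated by Et3N) attacks the less hindered arylpropanoyl carbonyl of 7 so that pivalate leaves, the auxiliary stereocentre not being involved.

Step 4
Reactants: 8 (S)-4-benzyl-3-[3-(3,4,5-trimethoxyphenyl)propanoyl]oxazolidin-2-one (two molecules)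
Product: 11 (2R,3R)-1,4-bis[(S)-4-benzyl-2-oxooxazolidin-3-yl]-2,3-bis(3,4,5-trimethoxybenzyl)butane-1,4-dione, via lithium Z-enolate 9 (not isolated), via trichlorotitanium Z-enolate 10 (not isolated)
Conditions: LiN(iPr)2 (LDA), THF, −78 °C; then TiCl4, −78 °C to rt
Reagents that add atoms: lithium diisopropylamide, CC(C)[N-]C(C)C.[Li+] (lithium, carried only by intermediate 9); titanium tetrachloride, Cl[Ti](Cl)(Cl)Cl (TiCl3 group, carried only by intermediate 10)
Why: LiN(iPr)2 gives the chelated Z-enolate 9, lithium–titanium exchange gives 10, and inner-sphere electron transfer from the enolate to the metal (tetravalent titanium becomes trivalent titanium) generates a transient carbonyl-stabilised α-radical that bonds through carbon to a second such unit, either radical to radical or radical to enolate followed by a second one-electron oxidation. The closest known reaction type is the oxidative homocoupling of metal enolates of chiral N-acyl oxazolidinones, which gives C2-symmetric 2,3-disubstituted succinic acid derivatives. No ring is closed; the only bond formed is the acyclic α-carbon to α-carbon bond that becomes C3–C4 of the lactone. Both new stereocentres are controlled by the (S)-benzyl groups of the two auxiliaries: in each metal-chelated, planar N-acyl unit the benzyl group covers one face, so the partner is accepted on the opposite face, the same sense as in alkylation of these enolates, which corresponds to R at each carbon. The step needs double facial selectivity, R,R over R,S and S,S, which rests on the rigid chelate and the Z geometry of 9 and 10; because the auxiliaries make all three isomers diastereomers, minor ones can be removed by crystallisation or chromatography of 11. Chemoselectivity should not be at risk because the enolate is oxidised far more easily than the trimethoxyphenyl rings, and with identical partners no cross-coupling question arises.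

Step 5
Reactants: 11 (2R,3R)-1,4-bis[(S)-4-benzyl-2-oxooxazolidin-3-yl]-2,3-bis(3,4,5-trimethoxybenzyl)butane-1,4-dione
Product: 12 (2R,3R)-2,3-bis(3,4,5-trimethoxybenzyl)butane-1,4-diol
Conditions: LiBH4, MeOH, THF, 0 °C to rt
Reagents that add atoms: none
Why: Reductive cleavage of N-acyl oxazolidinones by LiBH4 (methanol as protic additive accelerates hydride transfer), in which lithium coordination directs hydride to each exocyclic carbonyl and takes both acyl carbons down to CH2OH without touching the adjacent stereocentres, with auxiliary 6 released for recovery.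

Step 6
Reactants: 12 (2R,3R)-2,3-bis(3,4,5-trimethoxybenzyl)butane-1,4-diol
Product: 15 (−)-cubebininolide [(3R,4R)-3,4-bis(3,4,5-trimethoxybenzyl)oxolan-2-one], via hydroxy aldehyde 13 (not isolated), via lactol 14 (not isolated)
Conditions: TEMPO (cat.), PhI(OAc)2, CH2Cl2, rt
Reagents that add atoms: none
Why: Nitroxyl-catalysed oxidative lactonisation of a 1,4-diol, in which one primary alcohol is oxidised to 13, the remaining hydroxyl closes onto the aldehyde (5-exo-trig) to give 14, and 14 is oxidised to the lactone faster than a second CH2OH would react; the homotopic CH2OH groups of C2-symmetric 12 allow only one lactone, C3 and C4 are not touched, and the anomeric centre of 14 disappears in the carbonyl.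

Compound list
1 | 3,4,5-trimethoxybenzaldehyde | COc1cc(C=O)cc(OC)c1OC | starting material
2 | malonic acid | OC(=O)CC(=O)O | starting material
3 | 2-(3,4,5-trimethoxybenzylidene)malonic acid | COc1cc(C=C(C(=O)O)C(=O)O)cc(OC)c1OC | intermediate
4 | (E)-3,4,5-trimethoxycinnamic acid | COc1cc(/C=C/C(=O)O)cc(OC)c1OC | intermediate
5 | 3-(3,4,5-trimethoxyphenyl)propanoic acid | COc1cc(CCC(=O)O)cc(OC)c1OC | intermediate
6 | (S)-4-benzyl-2-oxazolidinone | O=C1N[C@@H](Cc2ccccc2)CO1 | starting material
7 | pivalic 3-(3,4,5-trimethoxyphenyl)propanoic anhydride | COc1cc(CCC(=O)OC(=O)C(C)(C)C)cc(OC)c1OC | intermediate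
8 | (S)-4-benzyl-3-[3-(3,4,5-trimethoxyphenyl)propanoyl]oxazolidin-2-one | COc1cc(CCC(=O)N2[C@@H](Cc3ccccc3)COC2=O)cc(OC)c1OC | intermediate
9 | lithium (Z)-enolate of 8 | COc1cc(C/C=C(\O[Li])N2[C@@H](Cc3ccccc3)COC2=O)cc(OC)c1OC | intermediate
10 | trichlorotitanium (Z)-enolate of 8 | COc1cc(C/C=C(\O[Ti](Cl)(Cl)Cl)N2[C@@H](Cc3ccccc3)COC2=O)cc(OC)c1OC | intermediate
11 | (2R,3R)-1,4-bis[(S)-4-benzyl-2-oxooxazolidin-3-yl]-2,3-bis(3,4,5-trimethoxybenzyl)butane-1,4-dione | O=C(N1[C@@H](Cc2ccccc2)COC1=O)[C@H](Cc1cc(OC)c(OC)c(OC)c1)[C@@H](Cc1cc(OC)c(OC)c(OC)c1)C(=O)N1[C@@H](Cc2ccccc2)COC1=O | intermediate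
12 | (2R,3R)-2,3-bis(3,4,5-trimethoxybenzyl)butane-1,4-diol | OC[C@H](Cc1cc(OC)c(OC)c(OC)c1)[C@H](CO)Cc1cc(OC)c(OC)c(OC)c1 | intermediate
13 | (2R,3R)-4-hydroxy-2,3-bis(3,4,5-trimethoxybenzyl)butanal | OC[C@H](Cc1cc(OC)c(OC)c(OC)c1)[C@H](C=O)Cc1cc(OC)c(OC)c(OC)c1 | intermediate
14 | (3R,4R)-3,4-bis(3,4,5-trimethoxybenzyl)oxolan-2-ol (both anomers) | COc1cc(C[C@H]2COC(O)[C@@H]2Cc2cc(OC)c(OC)c(OC)c2)cc(OC)c1OC | intermediate
15 | (−)-cubebininolide, (3R,4R)-3,4-bis(3,4,5-trimethoxybenzyl)oxolan-2-one | COc1cc(C[C@H]2COC(=O)[C@@H]2Cc2cc(OC)c(OC)c(OC)c2)cc(OC)c1OC | target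

Total step count: 6
Longest linear sequence: 6 steps (1 to 15)

Steps most likely to fail

Step 4. The risk is incomplete facial discrimination in the radical-type bond formation, or return of the enolate to 8 by protonation instead of coupling. The fallback sets out from 8 and comes back at 15, and introduces the two α-substituents one after the other by polar alkylation instead of dimerisation. Deprotonation of 8 with NaN(SiMe3)2 (THF, −78 °C) and alkylation with tert-butyl bromoacetate on the face away from the auxiliary benzyl group should give tert-butyl (R)-4-[(S)-4-benzyl-2-oxooxazolidin-3-yl]-4-oxo-3-(3,4,5-trimethoxybenzyl)butanoate F1. LiBH4 (MeOH, THF, 0 °C) then removes the auxiliary to give tert-butyl (R)-4-hydroxy-3-(3,4,5-trimethoxybenzyl)butanoate F2. TFA in CH2Cl2 at rt cleaves the tert-butyl ester and closes the ring to (R)-4-(3,4,5-trimethoxybenzyl)oxolan-2-one F3. Deprotonation of F3 with LiN(SiMe3)2 (THF, −78 °C) and alkylation with 3,4,5-trimethoxybenzyl bromide, trans to the existing benzyl group, should give 15 directly.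

Step 5. The risk is hydride attack at the ring carbonyl of the crowded imides (opening of the oxazolidinone instead of its expulsion), or stalling after only one auxiliary has left. The fallback sets out from 11 and comes back at 12, and separates cleavage from reduction. LiOH/H2O2 (THF–H2O, 0 °C; Na2SO3 quench) attacks the exocyclic carbonyl even of hindered imides and should give (2R,3R)-2,3-bis(3,4,5-trimethoxybenzyl)succinic acid F4 with recovery of 6. LiAlH4 in THF (0 °C to reflux) then reduces both carboxyl groups to give 12.

Step 6. The risk is oxidation of both hydroxymethyl groups before ring closure, or attack of the iodine oxidant on the electron-rich aryl rings. The fallback sets out from 11 and comes back at 15, and reaches the lactone oxidation level by reduction instead of oxidation. The succinic acid F4 is prepared as in the preceding fallback and closed with DCC in CH2Cl2 at rt to (3R,4R)-3,4-bis(3,4,5-trimethoxybenzyl)oxolane-2,5-dione F5. The two carbonyl groups of this C2-symmetric anhydride are homotopic, so reduction of one of them with NaBH4 (THF, 0 °C to rt, then aq. HCl) can give only 15.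

Further compounds
F1 | step 4 | tert-butyl (R)-4-[(S)-4-benzyl-2-oxooxazolidin-3-yl]-4-oxo-3-(3,4,5-trimethoxybenzyl)butanoate | CC(C)(C)OC(=O)C[C@@H](Cc1cc(OC)c(OC)c(OC)c1)C(=O)N1[C@@H](Cc2ccccc2)COC1=O
F2 | step 4 | tert-butyl (R)-4-hydroxy-3-(3,4,5-trimethoxybenzyl)butanoate | CC(C)(C)OC(=O)C[C@@H](Cc1cc(OC)c(OC)c(OC)c1)CO
F3 | step 4 | (R)-4-(3,4,5-trimethoxybenzyl)oxolan-2-one | O=C1C[C@@H](Cc2cc(OC)c(OC)c(OC)c2)CO1
F4 | step 5 | (2R,3R)-2,3-bis(3,4,5-trimethoxybenzyl)succinic acid | O=C(O)[C@H](Cc1cc(OC)c(OC)c(OC)c1)[C@@H](Cc1cc(OC)c(OC)c(OC)c1)C(=O)O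
F5 | step 6 | (3R,4R)-3,4-bis(3,4,5-trimethoxybenzyl)oxolane-2,5-dione | O=C1[C@H](Cc2cc(OC)c(OC)c(OC)c2)[C@@H](Cc2cc(OC)c(OC)c(OC)c2)C(=O)O1
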